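The retrosynthesis first removes the three O-methyl groups, the silyl ether and the two aryl–CHO bonds, then desaturates C2'–C3' of the side chain. It then cuts C4–C5 (five-membered ring) and C1'–C2' together, which gives a monocyclic cycloheptenyl triflate with an (E)-styrene tether and a 2-methylpropenylboronate.
The enabling feature: quaternary C4 and benzylic C1' are neighbours, C4 sits on alkene carbon C5 of the seven-membered ring, and C1' has no β-hydrogen (C4 on one side, arene on the other). This is the pattern left by syn addition of C5 and a carbon group across a C4=C1' styrene.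
The triflate comes from the C5 ketone. Cutting C5–O/C1–H (hydroboration) and C1–C2 (B-alkyl Suzuki coupling) leads to a 2-methylcycloheptanone. This is made by inserting C5 into a carvone-derived cyclohexanone.
Forward order: six-membered ring (carvone), then seven-membered ring, tether, five-membered ring and side chain in one cascade, and finally arene formylation and deprotection.
Stereochemistry: C7 comes from (R)-carvone and C10 from equilibration (trans to C7). C1 is set by hydroboration anti to the C10 methyl, which gives the cis C1/C10 pair that enolate alkylation would not give. C4 is set from C1, and C1' from the (E) geometry through syn addition and retention.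

Key step: step 12

Numbering and assumption: C1 ring-fusion CH, C2/C3 CH2, C4 quaternary C, C5=C6 ring alkene, C7 CH bearing carbinol carbon C11, C8/C9 CH2, C10 CH–CH3, C1' benzylic CH, C2' next side-chain carbon. α is the face of H-1 and β the opposite face. Rotation about the C1'–aryl bond is taken as fast, so the two free arene positions are equivalent and monoformylation gives one compound.

Step 1
Reactants: 1 (R)-(−)-carvone
Product: 2 (5R)-5-(2-hydroxypropan-2-yl)-2-methylcyclohex-2-en-1-one
Conditions: 50% aq H2SO4, 0 °C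
Reagents that add atoms: water, O
Why: Acid-catalysed Markovnikov hydration protonates the 1,1-disubstituted isopropenyl group to a tertiary cation that water captures, while the electron-poor enone alkene stays untouched at 0 °C and the carvone stereocentre (future C7) is not involved.

Step 2
Reactants: 2 (5R)-5-(2-hydroxypropan-2-yl)-2-methylcyclohex-2-en-1-one
Product: 3 (5R)-2-methyl-5-[2-(triethylsilyloxy)propan-2-yl]cyclohex-2-en-1-one
Conditions: TESOTf, 2,6-lutidine, CH2Cl2, −78 to 0 °C
Reagents that add atoms: triethylsilyl trifluoromethanesulfonate, CC[Si](CC)(CC)OS(=O)(=O)C(F)(F)F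
Why: Silylation of a tertiary alcohol with a silyl triflate and a hindered pyridine base masks the carbinol for the later enolate, organoboron and organolithium steps and leaves the enone alone at low temperature.

Step 3
Reactants: 3 (5R)-2-methyl-5-[2-(triethylsilyloxy)propan-2-yl]cyclohex-2-en-1-one
Product: 5 (2R,5R)-2-methyl-5-[2-(triethylsilyloxy)propan-2-yl]cyclohexan-1-one (trans), via cis ketone 4 (not isolated)
Conditions: H2 (1 atm), Pd/C, EtOAc, 23 °C; then NaOMe (0.2 equiv), MeOH, 23 °C
Reagents that add atoms: none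
Why: Heterogeneous hydrogenation saturates the only alkene, mainly anti to the side chain, and base-catalysed epimerisation alpha to the ketone then sets the methyl-bearing carbon (future C10) under thermodynamic control as the diequatorial trans-2,5 isomer.

Step 4
Reactants: 5 (2R,5R)-2-methyl-5-[2-(triethylsilyloxy)propan-2-yl]cyclohexan-1-one
Product: 7 (2R,5R)-2-methyl-5-[2-(triethylsilyloxy)propan-2-yl]cycloheptan-1-one (carbonyl carbon = C1, new CH2 = C5), via α-silyl ketone 6 (not isolated)
Conditions: TMSCHN2 (1.3 equiv), AlMe3 (1.2 equiv), CH2Cl2, −78 to −20 °C; then 10% aq citric acid, THF, 23 °C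
Reagents that add atoms: (trimethylsilyl)diazomethane, C[Si](C)(C)C=[N+]=[N-]
Why: In this Lewis-acid-promoted diazoalkane homologation (Tiffeneau–Demjanov type) the less substituted CH2 migrates with loss of N2, so the new carbon enters on the side away from the methyl group, and the α-silyl ketone is protodesilylated under mild acid that touches neither C10 nor the silyl ether.

Step 5
Reactants: 7 (2R,5R)-2-methyl-5-[2-(triethylsilyloxy)propan-2-yl]cycloheptan-1-one
Product: 9 (4R,7R)-7-methyl-4-[2-(triethylsilyloxy)propan-2-yl]cyclohept-1-en-1-yl trifluoromethanesulfonate (C1–OTf, C1=C5), via lithium enolate 8 (not isolated)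
Conditions: LiN(i-Pr)2, THF, −78 °C; then N-(5-chloro-2-pyridyl)triflimide, −78 to 0 °C
Reagents that add atoms: N-(5-chloropyridin-2-yl)bis(trifluoromethanesulfonyl)imide, FC(F)(F)S(=O)(=O)N(c1ccc(Cl)cn1)S(=O)(=O)C(F)(F)F
Why: Kinetic deprotonation at the open CH2 (C5) rather than at methyl-bearing C10, followed by O-sulfonylation of the enolate (enol triflate synthesis), fixes the C1=C5 double bond and leaves C10 unepimerised.

Step 6
Reactants: 10 2,4,6-trimethoxybenzaldehyde
Product: 11 (E)-2-methyl-3-(2,4,6-trimethoxyphenyl)prop-2-enal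
Conditions: Ph3P=C(CH3)CHO, toluene, 110 °C
Reagents that add atoms: 2-(triphenylphosphoranylidene)propanal, CC(C=O)=P(c1ccccc1)(c1ccccc1)c1ccccc1
Why: Wittig olefination with a stabilised, α-branched formyl ylide should give the (E)-enal, in which aryl and methyl are cis, as is usual for stabilised ylides and aromatic aldehydes.

Step 7
Reactants: 11 (E)-2-methyl-3-(2,4,6-trimethoxyphenyl)prop-2-enal
Product: 12 2-[(1E)-2-methylbuta-1,3-dien-1-yl]-1,3,5-trimethoxybenzene
Conditions: MePPh3Br, KOt-Bu, THF, 0 °C
Reagents that add atoms: methyltriphenylphosphonium bromide, C[P+](c1ccccc1)(c1ccccc1)c1ccccc1.[Br-]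
Why: Wittig methylenation of the enal with the non-stabilised ylide adds C2 as a terminal CH2 and does not disturb the geometry of the trisubstituted alkene.

Step 8
Reactants: 12 2-[(1E)-2-methylbuta-1,3-dien-1-yl]-1,3,5-trimethoxybenzene; 9 (4R,7R)-7-methyl-4-[2-(triethylsilyloxy)propan-2-yl]cyclohept-1-en-1-yl trifluoromethanesulfonate
Product: 14 (4R,7R)-7-methyl-1-[(3E)-3-methyl-4-(2,4,6-trimethoxyphenyl)but-3-en-1-yl]-4-[2-(triethylsilyloxy)propan-2-yl]cyclohept-1-ene, via B-alkyl-9-BBN 13 (not isolated)
Conditions: 12, 9-BBN (1.1 equiv), THF, 0 to 23 °C; then 9, PdCl2(dppf) (5 mol %), 3 M aq K3PO4, DMF, 50 °C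
Reagents that add atoms: none
Why: In this B-alkyl Suzuki–Miyaura coupling 9-BBN adds only to the monosubstituted vinyl end of the diene (boron on C2), and the primary alkylborane then couples with the enol triflate to form C1–C2 with both alkene geometries retained.

Step 9
Reactants: 14 (4R,7R)-7-methyl-1-[(3E)-3-methyl-4-(2,4,6-trimethoxyphenyl)but-3-en-1-yl]-4-[2-(triethylsilyloxy)propan-2-yl]cyclohept-1-ene
Product: 16 (1R,5R,7R,10R)-cycloheptanol with α-OH on C5, α-H and β-tether on C1, β-methyl on C10 and α-side chain on C7, via C5 borane 15 (not isolated)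
Conditions: 9-BBN (2.5 equiv), THF, 65 °C; then NaOH, H2O2, 0 to 23 °C
Reagents that add atoms: hydrogen peroxide, OO
Why: Hydroboration–oxidation adds H (to C1) and boron (to C5) syn from the α face, anti to the C10 methyl that allylic strain with the C1 chain holds pseudoaxial, so C1 is set cis to C10 and oxidation goes with retention, while the tether alkene is spared because the single B–H of the bulky reagent would have to deliver boron to C1' between two ortho-methoxy groups.

Step 10
Reactants: 16 (1R,5R,7R,10R)-cycloheptanol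
Product: 17 (1R,7R,10R)-cycloheptanone: C5 ketone with β-tether on C1, β-methyl on C10, α-side chain on C7
Conditions: Dess–Martin periodinane, NaHCO3, CH2Cl2, 0 to 23 °C
Reagents that add atoms: none
Why: Dess–Martin oxidation under buffered, non-basic conditions turns the C5 carbinol into the ketone without enolisation, so the cis C1/C10 relationship is kept.

Step 11
Reactants: 17 (1R,7R,10R)-cycloheptanone
Product: 19 (1R,7R,10R)-cycloheptenyl triflate: C5–OTf, C5=C6, (E)-styrene tether on C1, via lithium enolate 18 (not isolated)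
Conditions: LiN(i-Pr)2 (1.15 equiv), THF, −78 °C, 17 added to the base; then N-(5-chloro-2-pyridyl)triflimide, −78 °C
Reagents that add atoms: N-(5-chloropyridin-2-yl)bis(trifluoromethanesulfonyl)imide, FC(F)(F)S(=O)(=O)N(c1ccc(Cl)cn1)S(=O)(=O)C(F)(F)F
Why: Irreversible kinetic enolisation removes a proton from the C6 methylene and not the tertiary C1–H, and trapping at −78 °C with the reactive pyridyl triflimide (enol triflate synthesis) prevents enolate equilibration, so C1 is not scrambled.

Step 12
Reactants: 19 (1R,7R,10R)-cycloheptenyl triflate; 20 4,4,5,5-tetramethyl-2-(2-methylprop-1-en-1-yl)-1,3,2-dioxaborolane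
Product: 21 (1R,4R,7R,10R,1'S)-hydroazulene with a 2-methylprop-1-enyl group and the 2,4,6-trimethoxyphenyl group on C1'
Conditions: Pd(OAc)2 (10 mol %), PPh3 (22 mol %), K3PO4 (3 equiv), THF–H2O (10:1), 65 °C; 20 (1.5 equiv) added over 4 h
Reagents that add atoms: none
Why: Zerovalent palladium, formed from Pd(OAc)2 and PPh3, inserts into the C5–OTf bond, and the resulting cationic alkenylpalladium binds the tethered alkene and adds across it in a syn 5-exo-trig carbopalladation that forms C4–C5, closes the five-membered ring and places palladium on C1'. The closest known reaction type is the domino Heck–Suzuki sequence, in which a σ-alkylpalladium lacking β-hydrogen is intercepted by an organoboron reagent. Here quaternary C4 and the arene flank the metal-bearing carbon, so β-hydride elimination is impossible, η3-benzyl coordination stabilises the species long enough for the alkenyl group of 20 to move from boron to palladium, and reductive elimination with retention at carbon makes C1'–C2'. C4 is controlled by C1: with the tether β and the cis methyl on C10 also β, the alkene should reach C5 with its CH(Ar) terminus turned to the α face, on the side of H-1 and away from the C10–C9 flank, which leaves the C4 methyl β (4R). C1' follows from C4 through the (E) geometry (aryl cis to methyl), syn addition and retention, which together give 1'S. The selectivity needed is ring closure before cross-coupling at C5, and it is secured by the intramolecular five-membered insertion on a halide-free cationic palladium and by keeping the slowly transmetalating pinacol boronate at low concentration.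

Step 13
Reactants: 21 (1R,4R,7R,10R,1'S)-hydroazulene with 2-methylprop-1-enyl group
Product: 22 (1R,4R,7R,10R,1'S)-hydroazulene with isobutyl group on C1'
Conditions: H2 (1 atm), PtO2 (5 mol %), EtOAc, 23 °C, stopped after one equivalent of H2
Reagents that add atoms: none
Why: Heterogeneous hydrogenation selects by access to the surface, so the side-chain alkene with its open dimethyl terminus should be reduced before the C5=C6 alkene, which is buried between quaternary C4 and the silyloxyisopropyl-bearing C7, and platinum is chosen because it migrates double bonds less than palladium.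

Step 14
Reactants: 22 (1R,4R,7R,10R,1'S)-hydroazulene with isobutyl group
Product: 25 monoaldehyde: 22 with one formyl group between two methoxy groups of the arene, via aryllithium 23 (not isolated), via lithium hemiaminal alkoxide 24 (not isolated)
Conditions: n-BuLi (1.3 equiv), TMEDA, THF, 0 °C; then DMF, −78 to 0 °C; H2O work-up
Reagents that add atoms: N,N-dimethylformamide, CN(C)C=O
Why: Directed ortho-metalation removes an arene hydrogen flanked by two methoxy groups, by far the most acidic C–H present, and formylation of the aryllithium with DMF is basic enough in character to spare the ring alkene and the silyl ether that Lewis-acid formylations would endanger.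

Step 15
Reactants: 25 monoaldehyde
Product: 29 dialdehyde: 3,5-diformyl-2,4,6-trimethoxyphenyl group on C1', via amino alkoxide 26 (not isolated), via lithiated amino alkoxide 27 (not isolated), via bis(hemiaminal) alkoxide 28 (not isolated)
Conditions: LiN(CH3)CH2CH2N(CH3)2 (1.2 equiv, from the amine and n-BuLi), THF, −20 °C; then n-BuLi (2.5 equiv), −20 to 0 °C; then DMF, −78 to 0 °C; H2O work-up
Reagents that add atoms: N,N-dimethylformamide, CN(C)C=O
Why: Addition of the lithium amide masks the aldehyde in the flask as an α-amino alkoxide, a second directed ortho-metalation then takes the only remaining arene hydrogen (again between two methoxy groups), and DMF quench with aqueous work-up releases both formyl groups.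

Step 16
Reactants: 29 dialdehyde
Product: 30 tertiary alcohol: 29 without the triethylsilyl group
Conditions: HF·pyridine, pyridine, THF, 0 to 23 °C
Reagents that add atoms: none
Why: Fluoride-driven cleavage of the Si–O bond under pyridine-buffered conditions frees the C11 carbinol without ionising it and without affecting the aldehydes or the ring alkene.

Step 17
Reactants: 30 tertiary alcohol
Product: 31 target CNP0281883.3, (1R,4R,7R,10R,1'S)
Conditions: NaSEt (12 equiv), DMF, 110 °C; then 1 M HCl
Reagents that add atoms: none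
Why: Thiolate SN2 dealkylation of aryl methyl ethers works here because every methoxy group is ortho to a formyl group that stabilises the departing phenoxide, and the basic medium avoids acid-induced dehydration of the carbinol or addition of a phenol to C5=C6.

Compound list
1 | (R)-(−)-carvone | CC(=C)[C@@H]1CC=C(C)C(=O)C1 | starting material
2 | (5R)-5-(2-hydroxypropan-2-yl)-2-methylcyclohex-2-en-1-one | CC(C)(O)[C@@H]1CC=C(C)C(=O)C1 | intermediate
3 | (5R)-2-methyl-5-[2-(triethylsilyloxy)propan-2-yl]cyclohex-2-en-1-one | CC[Si](CC)(CC)OC(C)(C)[C@@H]1CC=C(C)C(=O)C1 | intermediate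
4 | (2S,5R)-2-methyl-5-[2-(triethylsilyloxy)propan-2-yl]cyclohexan-1-one (cis, not isolated) | CC[Si](CC)(CC)OC(C)(C)[C@@H]1CC[C@H](C)C(=O)C1 | intermediate
5 | (2R,5R)-2-methyl-5-[2-(triethylsilyloxy)propan-2-yl]cyclohexan-1-one (trans) | CC[Si](CC)(CC)OC(C)(C)[C@@H]1CC[C@@H](C)C(=O)C1 | intermediate
6 | (2R,5R)-2-methyl-5-[2-(triethylsilyloxy)propan-2-yl]-7-(trimethylsilyl)cycloheptan-1-one (epimers at the silyl-bearing carbon, not isolated) | CC[Si](CC)(CC)OC(C)(C)[C@@H]1CC[C@@H](C)C(=O)C([Si](C)(C)C)C1 | intermediate
7 | (2R,5R)-2-methyl-5-[2-(triethylsilyloxy)propan-2-yl]cycloheptan-1-one | CC[Si](CC)(CC)OC(C)(C)[C@@H]1CC[C@@H](C)C(=O)CC1 | intermediate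
8 | lithium enolate of 7, C1=C5 (not isolated) | CC[Si](CC)(CC)OC(C)(C)[C@@H]1CC[C@@H](C)C(O[Li])=CC1 | intermediate
9 | (4R,7R)-7-methyl-4-[2-(triethylsilyloxy)propan-2-yl]cyclohept-1-en-1-yl trifluoromethanesulfonate | CC[Si](CC)(CC)OC(C)(C)[C@@H]1CC[C@@H](C)C(OS(=O)(=O)C(F)(F)F)=CC1 | intermediate
10 | 2,4,6-trimethoxybenzaldehyde | COc1cc(OC)c(C=O)c(OC)c1 | starting material
11 | (E)-2-methyl-3-(2,4,6-trimethoxyphenyl)prop-2-enal | COc1cc(OC)c(/C=C(C)/C=O)c(OC)c1 | intermediate
12 | 2-[(1E)-2-methylbuta-1,3-dien-1-yl]-1,3,5-trimethoxybenzene | COc1cc(OC)c(/C=C(C)/C=C)c(OC)c1 | intermediate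
13 | 9-[(3E)-3-methyl-4-(2,4,6-trimethoxyphenyl)but-3-en-1-yl]-9-borabicyclo[3.3.1]nonane (not isolated) | COc1cc(OC)c(/C=C(C)/CCB2C3CCCC2CCC3)c(OC)c1 | intermediate
14 | (4R,7R)-7-methyl-1-[(3E)-3-methyl-4-(2,4,6-trimethoxyphenyl)but-3-en-1-yl]-4-[2-(triethylsilyloxy)propan-2-yl]cyclohept-1-ene | COc1cc(OC)c(/C=C(C)/CCC2=CC[C@H](C(C)(C)O[Si](CC)(CC)CC)CC[C@H]2C)c(OC)c1 | intermediate
15 | C5 9-BBN adduct of 14, boron and H-1 both α (not isolated) | COc3cc(OC)c(/C=C(C)/CC[C@H]1[C@H](B2C4CCCC2CCC4)C[C@H](C(C)(C)O[Si](CC)(CC)CC)CC[C@H]1C)c(OC)c3 | intermediate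
16 | (1R,5R,7R,10R)-cycloheptanol, C5 α-OH | COc3cc(OC)c(/C=C(C)/CC[C@H]1[C@H](O)C[C@H](C(C)(C)O[Si](CC)(CC)CC)CC[C@H]1C)c(OC)c3 | intermediate
17 | (1R,7R,10R)-cycloheptanone, C5 ketone | COc3cc(OC)c(/C=C(C)/CC[C@H]1C(=O)C[C@H](C(C)(C)O[Si](CC)(CC)CC)CC[C@H]1C)c(OC)c3 | intermediate
18 | lithium enolate of 17, C5=C6 (not isolated) | COc3cc(OC)c(/C=C(C)/CC[C@H]1C(O[Li])=C[C@H](C(C)(C)O[Si](CC)(CC)CC)CC[C@H]1C)c(OC)c3 | intermediate
19 | (1R,7R,10R)-cycloheptenyl triflate with (E)-styrene tether | COc3cc(OC)c(/C=C(C)/CC[C@H]1C(OS(=O)(=O)C(F)(F)F)=C[C@H](C(C)(C)O[Si](CC)(CC)CC)CC[C@H]1C)c(OC)c3 | intermediate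
20 | 4,4,5,5-tetramethyl-2-(2-methylprop-1-en-1-yl)-1,3,2-dioxaborolane | CC(C)=CB1OC(C)(C)C(C)(C)O1 | starting material
21 | (1R,4R,7R,10R,1'S)-hydroazulene with C1' 2-methylprop-1-enyl group | CC(C)=C[C@H](c3c(OC)cc(OC)cc3OC)[C@@]1(C)CC[C@H]2C1=C[C@H](C(C)(C)O[Si](CC)(CC)CC)CC[C@H]2C | intermediate
22 | (1R,4R,7R,10R,1'S)-hydroazulene with C1' isobutyl group | CC(C)C[C@H](c3c(OC)cc(OC)cc3OC)[C@@]1(C)CC[C@H]2C1=C[C@H](C(C)(C)O[Si](CC)(CC)CC)CC[C@H]2C | intermediate
23 | aryllithium from 22 (not isolated) | CC(C)C[C@H](c3c(OC)cc(OC)c([Li])c3OC)[C@@]1(C)CC[C@H]2C1=C[C@H](C(C)(C)O[Si](CC)(CC)CC)CC[C@H]2C | intermediate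
24 | lithium hemiaminal alkoxide from 23 and DMF (not isolated) | CC(C)C[C@H](c3c(OC)cc(OC)c(C(O[Li])N(C)C)c3OC)[C@@]1(C)CC[C@H]2C1=C[C@H](C(C)(C)O[Si](CC)(CC)CC)CC[C@H]2C | intermediate
25 | monoaldehyde | CC(C)C[C@H](c3c(OC)cc(OC)c(C=O)c3OC)[C@@]1(C)CC[C@H]2C1=C[C@H](C(C)(C)O[Si](CC)(CC)CC)CC[C@H]2C | intermediate
26 | α-amino alkoxide from 25 (not isolated) | CC(C)C[C@H](c3c(OC)cc(OC)c(C(O[Li])N(C)CCN(C)C)c3OC)[C@@]1(C)CC[C@H]2C1=C[C@H](C(C)(C)O[Si](CC)(CC)CC)CC[C@H]2C | intermediate
27 | ring-lithiated α-amino alkoxide (not isolated) | CC(C)C[C@H](c3c(OC)c([Li])c(OC)c(C(O[Li])N(C)CCN(C)C)c3OC)[C@@]1(C)CC[C@H]2C1=C[C@H](C(C)(C)O[Si](CC)(CC)CC)CC[C@H]2C | intermediate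
28 | bis(hemiaminal) alkoxide (not isolated) | CC(C)C[C@H](c3c(OC)c(C(O[Li])N(C)C)c(OC)c(C(O[Li])N(C)CCN(C)C)c3OC)[C@@]1(C)CC[C@H]2C1=C[C@H](C(C)(C)O[Si](CC)(CC)CC)CC[C@H]2C | intermediate
29 | dialdehyde, silyl ether | CC(C)C[C@H](c3c(OC)c(C=O)c(OC)c(C=O)c3OC)[C@@]1(C)CC[C@H]2C1=C[C@H](C(C)(C)O[Si](CC)(CC)CC)CC[C@H]2C | intermediate
30 | dialdehyde, free tertiary alcohol | CC(C)C[C@H](c3c(OC)c(C=O)c(OC)c(C=O)c3OC)[C@@]1(C)CC[C@H]2C1=C[C@H](C(C)(C)O)CC[C@H]2C | intermediate
31 | CNP0281883.3, (1R,4R,7R,10R,1'S) | CC(C)C[C@H](c1c(O)c(C=O)c(O)c(C=O)c1O)[C@@]1(C)CC[C@H]2C1=C[C@H](C(C)(C)O)CC[C@H]2C | target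

Total step count: 17.
Longest linear sequence: 15 steps from (R)-carvone (steps 1–5 and 8–17). Steps 6 and 7 form the two-step arene branch.

The three steps most likely to fail

**Step 12.** Three processes could spoil this step.
- Cross-coupling at C5 may occur before the ring closes.
- Boron-to-palladium transfer at the very crowded benzylic palladium may be too slow, so the intermediate decays.
- Facial selectivity at C4 may be poor.

The fallback keeps the ring closure but replaces boron capture with carbonylative termination. It sets out from 19. Pd(OAc)2, PPh3, CO (1 atm), MeOH and Et3N in DMF at 70 °C should run the same 5-exo carbopalladation. The small ligand CO should then insert at C1' and give the methyl ester F1. Reduction with i-Bu2AlH gives the primary alcohol F2, and Dess–Martin oxidation gives the aldehyde F3. Wittig olefination with Ph3P=C(CH3)2 brings the sequence back to the route at 21.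

**Step 9.** The tether alkene may be hydroborated in competition, or the reaction at the hindered ring alkene may be too slow at a temperature where selectivity still holds. The fallback introduces the styrene only after all B–H chemistry is finished.
- It sets out from 9, which is coupled with vinylboronic acid pinacol ester (PdCl2(dppf), K3PO4) to give the vinylcycloheptene F4.
- Excess 9-BBN (23 °C, then 65 °C) adds first to the vinyl group and then to the ring alkene, giving the bis(9-BBN) adduct F5.
- Aqueous K3PO4 destroys residual B–H. PdCl2(dppf) then couples only the primary B–C bond with the alkenyl iodide F7, which returns to the route at 15. This is oxidised as in step 9.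
- The iodide comes from the arylpropyne F6 by syn hydrozirconation and iodination (Cp2ZrHCl, then I2).
- F6 comes from commercial 2-iodo-1,3,5-trimethoxybenzene and propyne (PdCl2(PPh3)2, CuI, Et3N).

**Step 13.** Uptake of hydrogen may not stop after the side chain, or the ring double bond may migrate on the metal surface. The fallback shifts the problem to an alkene class that is easy to tell apart. It sets out from 19, and the cascade of step 12 is run with 2-methylallylboronic acid pinacol ester to give the 2-methylallyl compound F8. Its 1,1-disubstituted alkene is reduced with H2 and RhCl(PPh3)3, a catalyst that leaves hindered trisubstituted alkenes alone. This comes back to the route at 22.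

Further compounds
F1 | step 12 | methyl ester: 21 with CO2CH3 on C1' in place of the 2-methylpropenyl group (1'S) | COC(=O)[C@H](c3c(OC)cc(OC)cc3OC)[C@@]1(C)CC[C@H]2C1=C[C@H](C(C)(C)O[Si](CC)(CC)CC)CC[C@H]2C
F2 | step 12 | primary alcohol: CH2OH on C1' (1'S) | OC[C@H](c3c(OC)cc(OC)cc3OC)[C@@]1(C)CC[C@H]2C1=C[C@H](C(C)(C)O[Si](CC)(CC)CC)CC[C@H]2C
F3 | step 12 | aldehyde: CHO on C1' (1'S) | O=C[C@H](c3c(OC)cc(OC)cc3OC)[C@@]1(C)CC[C@H]2C1=C[C@H](C(C)(C)O[Si](CC)(CC)CC)CC[C@H]2C
F4 | step 9 | (4R,7R)-1-ethenyl-7-methyl-4-[2-(triethylsilyloxy)propan-2-yl]cyclohept-1-ene | C=CC1=CC[C@H](C(C)(C)O[Si](CC)(CC)CC)CC[C@H]1C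
F5 | step 9 | bis(9-BBN) adduct of F4, boron on C3 and on C5 (α) | C(CB1C2CCCC1CCC2)[C@H]3[C@H](B4C5CCCC4CCC5)C[C@H](C(C)(C)O[Si](CC)(CC)CC)CC[C@H]3C
F6 | step 9 | 1,3,5-trimethoxy-2-(prop-1-yn-1-yl)benzene | CC#Cc1c(OC)cc(OC)cc1OC
F7 | step 9 | 2-[(1E)-2-iodoprop-1-en-1-yl]-1,3,5-trimethoxybenzene | COc1cc(OC)c(/C=C(C)/I)c(OC)c1
F8 | step 13 | 2-methylallyl compound: 21 with CH2C(CH3)=CH2 on C1' (1'S) | C=C(C)C[C@H](c3c(OC)cc(OC)cc3OC)[C@@]1(C)CC[C@H]2C1=C[C@H](C(C)(C)O[Si](CC)(CC)CC)CC[C@H]2C
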